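The route rests on the C6–C7 bond, where the methylene on carbinol carbon C5 of the butenolide ring meets the vinylic CH of the C7=C8 olefin (lactone O1–C5, chain C6–C14, cyclohexanol ring C15–C20). A nickel-electrocatalytic decarboxylative alkenylation joins a (Z)-vinyl iodide, made by anti-carbomagnesiation of propargyl alcohol so that iodine and CH2O are cis, to the N-hydroxyphthalimide ester of (R)-malic acid acetonide. The step exploits that C6 is an unfunctionalised CH2 between the C5–O stereocentre and sp2 C7: C5–C6–CO2H is malic acid, and the surviving dioxolanone is the acyl donor for building the butenolide ring. One operation forges C6–C7 with olefin geometry and C5 configuration already in place.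

Key step: step 9

Remark on the chemistry: the cyclase in step 1 is used as a catalyst and is not counted as a starting material; in the numbering above C16 is the CMe2 carbon and C20 the C(OH)Me carbon.

Step 1
Reactants: 1 (5E)-6,10-dimethylundeca-5,9-dien-2-one ((E)-geranylacetone)
Product: 3 4-[(1S,2S)-2-hydroxy-2,6,6-trimethylcyclohexyl]butan-2-one, via bicyclic enol ether 2 (not isolated)
Conditions: squalene–hopene cyclase (Alicyclobacillus acidocaldarius, recombinant whole cells), citrate buffer pH 6, Triton X-100, 30 °C; then aq. HCl–THF, rt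
Reagents that add atoms: water, O
Why: Enzymatic proton-initiated cation–olefin cyclisation: the cyclase protonates the terminal olefin of the chair-folded substrate on one face only, the E-olefin adds anti so that the C15 side chain (S) and the C20–O bond (S) end up trans, the ketone oxygen terminates the cation as enol ether 2, and dilute acid then hydrates only this enol ether.

Step 2
Reactants: 3 4-[(1S,2S)-2-hydroxy-2,6,6-trimethylcyclohexyl]butan-2-one
Product: 5 (1S,2S)-2-(but-3-yn-1-yl)-1,3,3-trimethylcyclohexan-1-ol, via terminal enol phosphate 4 (not isolated)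
Conditions: LiN(i-Pr)2 (2.2 equiv.), THF, −78 °C; ClP(O)(OEt)2, −78 °C → rt; LiN(i-Pr)2 (2.5 equiv.), −78 °C → rt; aq. NH4Cl
Reagents that add atoms: none
Why: Kinetic deprotonation at the methyl group, O-phosphorylation and base-induced elimination of the enol phosphate convert the methyl ketone into the terminal alkyne (enol phosphate elimination), the hindered tertiary alkoxide staying unphosphorylated and both stereocentres being remote.

Step 3
Reactants: 5 (1S,2S)-2-(but-3-yn-1-yl)-1,3,3-trimethylcyclohexan-1-ol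
Product: 7 (1S,2S)-2-[(3E)-6-hydroxy-3-methylhex-3-en-1-yl]-1,3,3-trimethylcyclohexan-1-ol, via E-alkenylalane 6 (not isolated)
Conditions: Me3Al (3 equiv.), Cp2ZrCl2 (25 mol %), CH2Cl2, 0 °C → rt; volatiles removed; n-BuLi, THF–hexane, −30 °C; ethylene oxide, −30 °C → rt; aq. potassium sodium tartrate
Reagents that add atoms: trimethylaluminium, C[Al](C)C; ethylene oxide, C1CO1
Why: Zirconium-catalysed carboalumination adds methyl and aluminium syn across the terminal alkyne with methyl on the internal carbon, which fixes the E geometry of C11=C12, and the lithium alanate made from 6 opens ethylene oxide with retention at the vinylic carbon to add C10 and C9.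

Step 4
Reactants: 7 (1S,2S)-2-[(3E)-6-hydroxy-3-methylhex-3-en-1-yl]-1,3,3-trimethylcyclohexan-1-ol
Product: 8 (1S,2S)-2-[(3E)-6-bromo-3-methylhex-3-en-1-yl]-1,3,3-trimethylcyclohexan-1-ol
Conditions: CBr4, PPh3, CH2Cl2, 0 °C
Reagents that add atoms: carbon tetrabromide, BrC(Br)(Br)Br
Why: Appel reaction at the unhindered primary alcohol; the neopentyl-flanked tertiary alcohol does not react under these neutral conditions.

Step 5
Reactants: 8 (1S,2S)-2-[(3E)-6-bromo-3-methylhex-3-en-1-yl]-1,3,3-trimethylcyclohexan-1-ol; 9 prop-2-yn-1-ol (propargyl alcohol)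
Product: 12 (2Z)-2-{(3E)-6-[(1S,2S)-2-hydroxy-2,6,6-trimethylcyclohexyl]-4-methylhex-3-en-1-yl}-3-iodoprop-2-en-1-ol, via Grignard reagent 10 (not isolated), via chelated alkenylmagnesium alkoxide 11 (not isolated)
Conditions: EtMgBr (1.0 equiv.), THF, 0 °C; Mg, LiCl, THF, rt; added to BrMgOCH2C≡CH (from 9 and EtMgBr) and CuI (20 mol %), THF, −10 °C → rt; I2, −40 → 0 °C
Reagents that add atoms: iodine, [I][I]
Why: After the tertiary hydroxyl is masked as its magnesium alkoxide, magnesium insertion gives 10, whose copper-catalysed carbomagnesiation of the propargylic magnesium alkoxide places the alkyl group on the alkyne carbon next to CH2O in an anti sense and leaves the five-membered chelate 11, so that iodinolysis with retention puts iodine cis to CH2OH (Z at C7=C8).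

Step 6
Reactants: 12 (2Z)-2-{(3E)-6-[(1S,2S)-2-hydroxy-2,6,6-trimethylcyclohexyl]-4-methylhex-3-en-1-yl}-3-iodoprop-2-en-1-ol
Product: 13 (1S,2S)-2-{(3E,7Z)-8-iodo-7-[(methoxymethoxy)methyl]-3-methylocta-3,7-dien-1-yl}-1,3,3-trimethylcyclohexan-1-ol
Conditions: CH3OCH2Cl, i-Pr2NEt, CH2Cl2, 0 °C → rt
Reagents that add atoms: chloromethyl methyl ether, COCCl
Why: Acetal protection (O-alkylation with an α-chloro ether under amine base) of the primary allylic alcohol, which must not compete with the C5 hydroxyl for the ketene ylide in step 11; the tertiary alcohol is too hindered to react.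

Step 7
Reactants: 14 (R)-malic acid
Product: 15 [(4R)-2,2-dimethyl-5-oxo-1,3-dioxolan-4-yl]acetic acid
Conditions: 2,2-dimethoxypropane, p-TsOH·H2O (cat.), rt
Reagents that add atoms: 2,2-dimethoxypropane, COC(C)(C)OC
Why: Acid-catalysed acetal exchange ties the α-hydroxy acid into the five-membered dioxolanone, which protects the C5 oxygen, activates the future C4 carbonyl and leaves the β-carboxyl free, without touching the stereocentre.

Step 8
Reactants: 15 [(4R)-2,2-dimethyl-5-oxo-1,3-dioxolan-4-yl]acetic acid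
Product: 16 1,3-dioxoisoindolin-2-yl [(4R)-2,2-dimethyl-5-oxo-1,3-dioxolan-4-yl]acetate
Conditions: N-hydroxyphthalimide, N,N′-diisopropylcarbodiimide, DMAP (cat.), CH2Cl2, rt
Reagents that add atoms: N-hydroxyphthalimide, O=C1c2ccccc2C(=O)N1O
Why: Carbodiimide esterification with N-hydroxyphthalimide gives the redox-active ester under neutral conditions that leave the dioxolanone closed.

Step 9
Reactants: 13 (1S,2S)-2-{(3E,7Z)-8-iodo-7-[(methoxymethoxy)methyl]-3-methylocta-3,7-dien-1-yl}-1,3,3-trimethylcyclohexan-1-ol; 16 1,3-dioxoisoindolin-2-yl [(4R)-2,2-dimethyl-5-oxo-1,3-dioxolan-4-yl]acetate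
Product: 17 (5R)-5-{(2Z,6E)-9-[(1S,2S)-2-hydroxy-2,6,6-trimethylcyclohexyl]-3-[(methoxymethoxy)methyl]-7-methylnona-2,6-dien-1-yl}-2,2-dimethyl-1,3-dioxolan-4-one
Conditions: 16 (2 equiv.), NiCl2·6H2O (20 mol %), 2,2′-bipyridine (20 mol %), AgNO3 (30 mol %), LiCl, DMF, Mg anode, reticulated vitreous carbon cathode, constant current, rt
Reagents that add atoms: none
Why: Cathodic reduction of the divalent nickel–bipyridine complex gives low-valent nickel that adds oxidatively to the C7–I bond of 13 with retention of the Z geometry, while single-electron reduction of 16 expels phthalimide anion and CO2 and leaves the primary C6 radical; this radical is captured by the alkenylnickel species and reductive elimination from trivalent nickel forges C6–C7. The closest known reaction type is the nickel-electrocatalytic decarboxylative alkenylation of redox-active esters with alkenyl iodides on a silver-nanoparticle-coated cathode, established for terpenoid polyene chains. No ring is closed and no stereocentre is created: C5 comes unchanged from (R)-malic acid because the radical is on the adjacent carbon, and the C7=C8 geometry is that of the iodide. The step needs chemoselective activation of the C–I bond and the ester N–O bond beside an electrophilic dioxolanone, a free tertiary alcohol and two acetals, which the neutral, base-free reductive medium secures. It also needs a radical that is captured before it rearranges, secured by keeping C4 at the ester level in a ring without any olefin, so that neither acyl migration nor 3-exo closure onto a butenolide can compete.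

Step 10
Reactants: 17 (5R)-5-{(2Z,6E)-9-[(1S,2S)-2-hydroxy-2,6,6-trimethylcyclohexyl]-3-[(methoxymethoxy)methyl]-7-methylnona-2,6-dien-1-yl}-2,2-dimethyl-1,3-dioxolan-4-one
Product: 19 (3R,5Z,9E)-3-hydroxy-12-[(1S,2S)-2-hydroxy-2,6,6-trimethylcyclohexyl]-1-(methoxymethoxy)-6-[(methoxymethoxy)methyl]-10-methyldodeca-5,9-dien-2-one, via lithium hemiketal 18 (not isolated)
Conditions: Bu3SnCH2OCH2OCH3, n-BuLi, THF, −78 °C (gives LiCH2OCH2OCH3, 2.5 equiv.); 17, −78 °C; aq. NH4Cl
Reagents that add atoms: tributyl[(methoxymethoxy)methyl]stannane, CCCC[Sn](CCCC)(CCCC)COCOC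
Why: Tin–lithium exchange gives the α-alkoxymethyllithium, which adds once to the activated ester carbonyl of the dioxolanone at −78 °C (one further equivalent is consumed by the tertiary hydroxyl), and the lithium hemiketal 18 collapses only on work-up with loss of acetone to the α-hydroxy ketone with C5 unchanged (acyl substitution through a stable tetrahedral intermediate).

Step 11
Reactants: 19 (3R,5Z,9E)-3-hydroxy-12-[(1S,2S)-2-hydroxy-2,6,6-trimethylcyclohexyl]-1-(methoxymethoxy)-6-[(methoxymethoxy)methyl]-10-methyldodeca-5,9-dien-2-one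
Product: 21 (5R)-5-{(2Z,6E)-9-[(1S,2S)-2-hydroxy-2,6,6-trimethylcyclohexyl]-3-[(methoxymethoxy)methyl]-7-methylnona-2,6-dien-1-yl}-4-[(methoxymethoxy)methyl]furan-2(5H)-one, via acyl ylide 20 (not isolated)
Conditions: Ph3P=C=C=O (1.3 equiv.), toluene, 90 °C
Reagents that add atoms: ketenylidenetriphenylphosphorane, O=C=C=P(c1ccccc1)(c1ccccc1)c1ccccc1
Why: The C5 hydroxyl adds to the ketene carbon of the ylide to give acyl ylide 20, whose intramolecular Wittig olefination of the neighbouring ketone closes the butenolide ring (five-membered, C2 and the C5 oxygen necessarily cis on C3=C4) under neutral conditions that do not epimerise C5.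

Step 12
Reactants: 21 (5R)-5-{(2Z,6E)-9-[(1S,2S)-2-hydroxy-2,6,6-trimethylcyclohexyl]-3-[(methoxymethoxy)methyl]-7-methylnona-2,6-dien-1-yl}-4-[(methoxymethoxy)methyl]furan-2(5H)-one
Product: 22 (5R)-4-(hydroxymethyl)-5-{(2Z,6E)-3-(hydroxymethyl)-9-[(1S,2S)-2-hydroxy-2,6,6-trimethylcyclohexyl]-7-methylnona-2,6-dien-1-yl}furan-2(5H)-one
Conditions: MgBr2·OEt2, n-BuSH, Et2O, rt
Reagents that add atoms: none
Why: Lewis-acid-assisted thiolysis of both methoxymethyl acetals, chosen because it avoids the protic acid that could ionise the tertiary alcohol towards the C11=C12 olefin.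

Compound list
1 | (5E)-6,10-dimethylundeca-5,9-dien-2-one ((E)-geranylacetone) | CC(=O)CC/C=C(\C)CCC=C(C)C | starting material
2 | (4aS,8aS)-2,5,5,8a-tetramethyl-4a,5,6,7,8,8a-hexahydro-4H-chromene (trans-fused bicyclic enol ether) | CC1=CC[C@H]2C(C)(C)CCC[C@]2(C)O1 | intermediate
3 | 4-[(1S,2S)-2-hydroxy-2,6,6-trimethylcyclohexyl]butan-2-one | CC(=O)CC[C@H]1C(C)(C)CCC[C@]1(C)O | intermediate
4 | diethyl 4-[(1S,2S)-2-hydroxy-2,6,6-trimethylcyclohexyl]but-1-en-2-yl phosphate (present as its lithium alkoxide) | C=C(OP(=O)(OCC)OCC)CC[C@H]1C(C)(C)CCC[C@]1(C)O | intermediate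
5 | (1S,2S)-2-(but-3-yn-1-yl)-1,3,3-trimethylcyclohexan-1-ol | C#CCC[C@H]1C(C)(C)CCC[C@]1(C)O | intermediate
6 | dimethyl{(1E)-2-methyl-4-[(1S,2S)-2-(dimethylaluminooxy)-2,6,6-trimethylcyclohexyl]but-1-en-1-yl}alane (aluminium cis to the new methyl) | C[Al](C)/C=C(\C)CC[C@H]1C(C)(C)CCC[C@]1(C)O[Al](C)C | intermediate
7 | (1S,2S)-2-[(3E)-6-hydroxy-3-methylhex-3-en-1-yl]-1,3,3-trimethylcyclohexan-1-ol | OCC/C=C(\C)CC[C@H]1C(C)(C)CCC[C@]1(C)O | intermediate
8 | (1S,2S)-2-[(3E)-6-bromo-3-methylhex-3-en-1-yl]-1,3,3-trimethylcyclohexan-1-ol | BrCC/C=C(\C)CC[C@H]1C(C)(C)CCC[C@]1(C)O | intermediate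
9 | prop-2-yn-1-ol (propargyl alcohol) | C#CCO | starting material
10 | Grignard reagent of 8 at C9, tertiary oxygen as bromomagnesium alkoxide | Br[Mg]CC/C=C(\C)CC[C@H]1C(C)(C)CCC[C@]1(C)O[Mg]Br | intermediate
11 | 2,5-dihydro-1,2-oxamagnesole chelate: magnesium bridging C7 and the CH2O oxygen, C8 carrying the C9–C20 chain | C1=C(CC/C=C(\C)CC[C@H]2C(C)(C)CCC[C@]2(C)O[Mg]Br)CO[Mg]1 | intermediate
12 | (2Z)-2-{(3E)-6-[(1S,2S)-2-hydroxy-2,6,6-trimethylcyclohexyl]-4-methylhex-3-en-1-yl}-3-iodoprop-2-en-1-ol | OC/C(=C\I)CC/C=C(\C)CC[C@H]1C(C)(C)CCC[C@]1(C)O | intermediate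
13 | (1S,2S)-2-{(3E,7Z)-8-iodo-7-[(methoxymethoxy)methyl]-3-methylocta-3,7-dien-1-yl}-1,3,3-trimethylcyclohexan-1-ol | COCOC/C(=C\I)CC/C=C(\C)CC[C@H]1C(C)(C)CCC[C@]1(C)O | intermediate
14 | (R)-malic acid | OC(=O)C[C@@H](O)C(=O)O | starting material
15 | [(4R)-2,2-dimethyl-5-oxo-1,3-dioxolan-4-yl]acetic acid | OC(=O)C[C@H]1OC(C)(C)OC1=O | intermediate
16 | 1,3-dioxoisoindolin-2-yl [(4R)-2,2-dimethyl-5-oxo-1,3-dioxolan-4-yl]acetate | O=C(C[C@H]1OC(C)(C)OC1=O)ON1C(=O)c2ccccc2C1=O | intermediate
17 | (5R)-5-{(2Z,6E)-9-[(1S,2S)-2-hydroxy-2,6,6-trimethylcyclohexyl]-3-[(methoxymethoxy)methyl]-7-methylnona-2,6-dien-1-yl}-2,2-dimethyl-1,3-dioxolan-4-one | COCOC/C(=C\C[C@H]1OC(C)(C)OC1=O)CC/C=C(\C)CC[C@H]2C(C)(C)CCC[C@]2(C)O | intermediate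
18 | dilithium alkoxide of the hemiketal formed by addition of CH2OCH2OCH3 to the dioxolanone carbonyl of 17 (mixture at the hemiketal carbon) | COCOC/C(=C\C[C@H]1OC(C)(C)OC1(O[Li])COCOC)CC/C=C(\C)CC[C@H]2C(C)(C)CCC[C@]2(C)O[Li] | intermediate
19 | (3R,5Z,9E)-3-hydroxy-12-[(1S,2S)-2-hydroxy-2,6,6-trimethylcyclohexyl]-1-(methoxymethoxy)-6-[(methoxymethoxy)methyl]-10-methyldodeca-5,9-dien-2-one | COCOC/C(=C\C[C@@H](O)C(=O)COCOC)CC/C=C(\C)CC[C@H]1C(C)(C)CCC[C@]1(C)O | intermediate
20 | (triphenylphosphoranylidene)acetate ester of the C5 hydroxyl of 19 | COCOC/C(=C\C[C@@H](OC(=O)C=P(c1ccccc1)(c1ccccc1)c1ccccc1)C(=O)COCOC)CC/C=C(\C)CC[C@H]2C(C)(C)CCC[C@]2(C)O | intermediate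
21 | (5R)-5-{(2Z,6E)-9-[(1S,2S)-2-hydroxy-2,6,6-trimethylcyclohexyl]-3-[(methoxymethoxy)methyl]-7-methylnona-2,6-dien-1-yl}-4-[(methoxymethoxy)methyl]furan-2(5H)-one | COCOC/C(=C\C[C@H]1OC(=O)C=C1COCOC)CC/C=C(\C)CC[C@H]2C(C)(C)CCC[C@]2(C)O | intermediate
22 | (5R)-4-(hydroxymethyl)-5-{(2Z,6E)-3-(hydroxymethyl)-9-[(1S,2S)-2-hydroxy-2,6,6-trimethylcyclohexyl]-7-methylnona-2,6-dien-1-yl}furan-2(5H)-one | C/C(=C\CC/C(=C/C[C@H]1OC(=O)C=C1CO)CO)CC[C@H]1C(C)(C)CCC[C@]1(C)O | target

Total step count: 12. Longest linear sequence: 10 steps (steps 1–6, then 9–12, from 1 to 22); steps 7 and 8 form the short branch from 14.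

Steps most likely to fail

Step 9. The β-oxygenated primary C6 radical may be reduced or dimerise before nickel captures it, an alkylnickel intermediate may lose the β-alkoxide, or the Z-alkenylnickel may isomerise. The fallback forms the same bond by polar chemistry and sets out from 13. Deprotonation and iodine–magnesium exchange with i-PrMgCl·LiCl (THF, −20 °C) should give the Z-alkenylmagnesium, which with CuI (10 mol %) opens commercial methyl (R)-glycidate at its CH2 terminus (−40 °C) to give the α-hydroxy ester F1. LiOH in THF–water then gives the α-hydroxy acid F2, and 2,2-dimethoxypropane with pyridinium p-toluenesulfonate closes the dioxolanone, which comes back to the route at 17.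

Step 10. The organolithium may enolise the dioxolanone instead of adding, eroding C5, or the hemiketal may collapse early and take up a second equivalent. The fallback passes through an amide and sets out from 17. MeNH(OMe)·HCl with i-PrMgCl (THF, −20 °C) should open the dioxolanone, with loss of acetone, to the α-hydroxy N-methoxy-N-methylamide F3. Its chelated alkoxide takes up LiCH2OCH2OCH3 once (THF, −78 °C) and releases the ketone only on work-up, which comes back to the route at 19.

Step 1. The wild-type cyclase may turn over this short substrate too slowly, so that material supply rather than selectivity fails. The fallback uses a chemical chiral proton source and sets out from 1. A stoichiometric Lewis-acid-assisted chiral Brønsted acid made from SnCl4 and 2-benzyloxy-2′-hydroxy-1,1′-binaphthyl (toluene, −78 °C) should induce the same anti cyclisation with ketone-oxygen termination; the binaphthol antipode that leads to the (4aS,8aS) series is used. It comes back to the route at enol ether 2, which is hydrolysed to 3 as in step 1; this fallback makes no compound outside the list (F0).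

Further compounds
F1 | step 9 | methyl (2R,4Z,8E)-2-hydroxy-11-[(1S,2S)-2-hydroxy-2,6,6-trimethylcyclohexyl]-5-[(methoxymethoxy)methyl]-9-methylundeca-4,8-dienoate | COCOC/C(=C\C[C@@H](O)C(=O)OC)CC/C=C(\C)CC[C@H]1C(C)(C)CCC[C@]1(C)O
F2 | step 9 | (2R,4Z,8E)-2-hydroxy-11-[(1S,2S)-2-hydroxy-2,6,6-trimethylcyclohexyl]-5-[(methoxymethoxy)methyl]-9-methylundeca-4,8-dienoic acid | COCOC/C(=C\C[C@@H](O)C(=O)O)CC/C=C(\C)CC[C@H]1C(C)(C)CCC[C@]1(C)O
F3 | step 10 | (2R,4Z,8E)-2-hydroxy-11-[(1S,2S)-2-hydroxy-2,6,6-trimethylcyclohexyl]-N-methoxy-5-[(methoxymethoxy)methyl]-N,9-dimethylundeca-4,8-dienamide | COCOC/C(=C\C[C@@H](O)C(=O)N(C)OC)CC/C=C(\C)CC[C@H]1C(C)(C)CCC[C@]1(C)O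
F0 | step 1 | none | none
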